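## Retrosynthetic overview

1. Last disconnection: the three phenolic O–Si bonds (7, 3', 5'), i.e. global desilylation of the tris-TBS ether of the target.
2. Key disconnection: the C6–C1'' (ring–geranyl) bond, made by a clay-promoted [1,3]-sigmatropic O→C geranyl shift from the neighbouring 5-O-geranyl ether.
3. The 5-O-geranyl ether comes from Mitsunobu coupling of geraniol with the chelated 5-OH of the 7,3',5'-trisilylated flavanone.
4. Rings: none is formed. Rings A, B and the pyranone ring C with its (2S) centre are bought together as natural (2S)-5,7,3',5'-tetrahydroxyflavanone, and every step is kept non-basic so that C2 cannot racemise through the chalcone.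

Assumption: (2S)-5,7,3',5'-tetrahydroxyflavanone is bought as the enantiopure plant isolate from natural-product suppliers (a catalogue compound, not a bulk chemical), and its ee is confirmed by chiral HPLC before use.

## Route

Step 1
Reactants: 1 (2S)-5,7,3',5'-tetrahydroxyflavanone
Product: 2 (2S)-7-(tert-butyldimethylsilyloxy)-2-[3,5-bis(tert-butyldimethylsilyloxy)phenyl]-5-hydroxychroman-4-one
Conditions: TBSCl (3.3 equiv), imidazole (6 equiv), DMF, 0 °C → rt
Reagents that add atoms: tert-butyldimethylsilyl chloride (TBSCl), CC(C)(C)[Si](C)(C)Cl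
Why: Imidazole-mediated silyl etherification takes the three unhindered phenols (7, 3', 5') while the 5-OH, hydrogen-bonded to the peri C4 carbonyl, stays free, and imidazole is too weak a base to open the pyranone by retro-oxa-Michael reaction, so C2 stays S.

Step 2
Reactants: 2 (2S)-7,3',5'-tris-O-TBS-5-hydroxyflavanone; 3 geraniol
Product: 4 (2S)-7-(tert-butyldimethylsilyloxy)-2-[3,5-bis(tert-butyldimethylsilyloxy)phenyl]-5-{[(2E)-3,7-dimethylocta-2,6-dien-1-yl]oxy}chroman-4-one
Conditions: PPh3 (1.5 equiv), DIAD (1.5 equiv), THF, 0 °C → rt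
Reagents that add atoms: none
Why: Mitsunobu etherification, in which the chelated 5-OH (the only acidic OH left) displaces the oxyphosphonium of the primary allylic alcohol by SN2 at C1 (no allylic transposition, E alkene kept) under neutral conditions that leave the silyl ethers and C2 untouched.

Step 3
Reactants: 4 (2S)-5-O-geranyl-7,3',5'-tris-O-TBS-flavanone
Product: 5 (2S)-7-(tert-butyldimethylsilyloxy)-2-[3,5-bis(tert-butyldimethylsilyloxy)phenyl]-6-[(2E)-3,7-dimethylocta-2,6-dien-1-yl]-5-hydroxychroman-4-one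
Conditions: Montmorillonite K10 (oven-dried, ca. 2 wt equiv), CH2Cl2, 0 °C, 1–2 h
Reagents that add atoms: none
Why: Montmorillonite K10-promoted [1,3]-sigmatropic O→C shift of the allyl aryl ether (a formal, tight-ion-pair Claisen-type isomerisation known for 5-O-prenyl flavanones and ortho-acyl aryl geranyl ethers) hands the geranyl group through its primary terminus to the adjacent, doubly O-activated C6, so the E chain arrives unrearranged and the mild acid at 0 °C does not open the pyranone, leaving C2 as S.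

Step 4
Reactants: 5 (2S)-6-geranyl-7,3',5'-tris-O-TBS-5-hydroxyflavanone
Product: 6 Schizolaenone C, (2S)-2-(3,5-dihydroxyphenyl)-6-[(2E)-3,7-dimethylocta-2,6-dien-1-yl]-5,7-dihydroxychroman-4-one
Conditions: TBAF (3.5 equiv), AcOH (3.5 equiv), THF, 0 °C
Reagents that add atoms: none
Why: Fluoride-mediated desilylation buffered with acetic acid frees the three phenols without building up phenoxide, which avoids retro-oxa-Michael racemisation at C2, 6→8 isomerisation and acid cyclisation of the geranyl chain onto the ortho phenols.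

## Compound list

1 | (2S)-5,7,3',5'-tetrahydroxyflavanone [(2S)-2-(3,5-dihydroxyphenyl)-5,7-dihydroxychroman-4-one] | O=C1C[C@@H](c2cc(O)cc(O)c2)Oc2cc(O)cc(O)c12 | starting material
2 | (2S)-7-(TBS-oxy)-2-[3,5-bis(TBS-oxy)phenyl]-5-hydroxychroman-4-one | O=C1C[C@@H](c2cc(O[Si](C)(C)C(C)(C)C)cc(O[Si](C)(C)C(C)(C)C)c2)Oc2cc(O[Si](C)(C)C(C)(C)C)cc(O)c12 | intermediate
3 | geraniol [(2E)-3,7-dimethylocta-2,6-dien-1-ol] | CC(C)=CCC/C(C)=C/CO | starting material
4 | (2S)-7-(TBS-oxy)-2-[3,5-bis(TBS-oxy)phenyl]-5-(geranyloxy)chroman-4-one | O=C1C[C@@H](c2cc(O[Si](C)(C)C(C)(C)C)cc(O[Si](C)(C)C(C)(C)C)c2)Oc2cc(O[Si](C)(C)C(C)(C)C)cc(OC/C=C(\C)CCC=C(C)C)c12 | intermediate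
5 | (2S)-7-(TBS-oxy)-2-[3,5-bis(TBS-oxy)phenyl]-6-[(2E)-geranyl]-5-hydroxychroman-4-one | CC(C)=CCC/C(C)=C/Cc1c(O[Si](C)(C)C(C)(C)C)cc2c(c1O)C(=O)C[C@@H](c1cc(O[Si](C)(C)C(C)(C)C)cc(O[Si](C)(C)C(C)(C)C)c1)O2 | intermediate
6 | Schizolaenone C [(2S)-6-geranyl-5,7,3',5'-tetrahydroxyflavanone] | CC(C)=CCC/C(C)=C/Cc1c(O)cc2c(c1O)C(=O)C[C@@H](c1cc(O)cc(O)c1)O2 | target

## Count and risks

Total steps: 4. Longest linear sequence: 4 (1 → 2 → 4 → 5 → 6).

**Step 3 (clay-promoted geranyl shift) – most likely to fail.** The risks are competing migration to C8, loss of the geranyl group back to 2, intermolecular alkylation of the silyloxy-substituted B ring, and chroman formation. The fallback sets out from 2 and replaces the rearrangement by halogenation and cross-coupling. Iodination ortho to the chelated 5-OH (benzyltrimethylammonium dichloroiodate, CaCO3, CH2Cl2–MeOH, rt) gives (2S)-6-iodo-7-(TBS-oxy)-2-[3,5-bis(TBS-oxy)phenyl]-5-hydroxychroman-4-one F1. Stille coupling (Pd(PPh3)4, toluene, 90 °C) with tributyl[(2E)-geranyl]stannane F2 (from geranyl chloride and Bu3SnLi, THF, –78 °C) then delivers the linear E-geranyl arene. The fallback comes back to the route at 5.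

**Step 2 (Mitsunobu on the hindered, hydrogen-bonded 5-OH).** The risk is sluggish or incomplete etherification. The fallback sets out from 2 and uses π-allyl palladium chemistry instead of redox condensation. Tsuji–Trost O-allylation (Pd(PPh3)4 cat., THF, rt) with geranyl methyl carbonate F3 (from 3 and methyl chloroformate/pyridine) gives the linear ether; the methoxide released on ionisation is the only base. It comes back to the route at 4.

**Step 1 (selective trisilylation of four phenols).** The risks are partial 5-O-silylation or lability of the activated 7-O-silyl ether on handling. The fallback sets out from 1 and changes the protecting-group strategy to esters. Ac2O/pyridine at 0 °C gives (2S)-7-acetoxy-2-(3,5-diacetoxyphenyl)-5-hydroxychroman-4-one F4. Mitsunobu coupling with 3 gives the 5-O-geranyl ether (2S)-7-acetoxy-2-(3,5-diacetoxyphenyl)-5-(geranyloxy)chroman-4-one F5. The K10 shift gives (2S)-7-acetoxy-2-(3,5-diacetoxyphenyl)-6-[(2E)-geranyl]-5-hydroxychroman-4-one F6. Neutral methanolysis of the aryl acetates (NH4OAc, aq. MeOH, rt, ee checked) comes back to the route at 6.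

## Further compounds

F1 | step 3 | (2S)-6-iodo-7-(TBS-oxy)-2-[3,5-bis(TBS-oxy)phenyl]-5-hydroxychroman-4-one | Ic1c(O[Si](C)(C)C(C)(C)C)cc2c(c1O)C(=O)C[C@@H](c1cc(O[Si](C)(C)C(C)(C)C)cc(O[Si](C)(C)C(C)(C)C)c1)O2
F2 | step 3 | tributyl[(2E)-3,7-dimethylocta-2,6-dien-1-yl]stannane | CC(C)=CCC/C(C)=C/C[Sn](CCCC)(CCCC)CCCC
F3 | step 2 | geranyl methyl carbonate | COC(=O)OC/C=C(\C)CCC=C(C)C
F4 | step 1 | (2S)-7-acetoxy-2-(3,5-diacetoxyphenyl)-5-hydroxychroman-4-one | O=C1C[C@@H](c2cc(OC(C)=O)cc(OC(C)=O)c2)Oc2cc(OC(C)=O)cc(O)c12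
F5 | step 1 | (2S)-7-acetoxy-2-(3,5-diacetoxyphenyl)-5-(geranyloxy)chroman-4-one | O=C1C[C@@H](c2cc(OC(C)=O)cc(OC(C)=O)c2)Oc2cc(OC(C)=O)cc(OC/C=C(\C)CCC=C(C)C)c12
F6 | step 1 | (2S)-7-acetoxy-2-(3,5-diacetoxyphenyl)-6-[(2E)-geranyl]-5-hydroxychroman-4-one | CC(C)=CCC/C(C)=C/Cc1c(OC(C)=O)cc2c(c1O)C(=O)C[C@@H](c1cc(OC(C)=O)cc(OC(C)=O)c1)O2
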